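The cyclohexadienone ring (C1 carbonyl, C2 allyl, C4 quaternary, C5 enol ether) is cut at C3–C4 and C5–C6. The C4–C5 unit with its two oxygens is an α-hydroxy acid in disguise (C4 α-carbon, C5 carboxyl carbon); C3–C2–C1–C6 is an allylated β-chlorovinyl methyl ketone. The acid is held in a cis-2-tert-butyl-1,3-dioxolan-4-one, a temporary ring. In one flask its dienolate is vinylated at C4 anti to tert-butyl, setting the quaternary centre, and the methyl ketone enolate then acylates at C5 with loss of pivaldehyde. An acetonide across O4/O5 later makes the methyl enol ether regiospecific.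

Key step: step 5

Assumption: the (S)-configured ligand in step 2 is taken to deliver the (S)-hydroxy acid; if the sense of induction is the opposite, the antipodal ligand is used.

Step 1
Reactants: 1 3,4-dimethoxybenzaldehyde; 2 2-oxobutanoic acid
Product: 3 (E)-4-(3,4-dimethoxyphenyl)-3-methyl-2-oxobut-3-enoic acid
Conditions: KOH (2.2 equiv), MeOH–H2O, 0 °C to rt; then aq. HCl
Reagents that add atoms: none
Why: Claisen–Schmidt-type aldol condensation at C3, the only enolisable position of the α-keto acid, should give after dehydration the conjugated (E)-alkene (aryl trans to the keto acid residue), which is the side-chain geometry of the target.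

Step 2
Reactants: 3 (E)-4-(3,4-dimethoxyphenyl)-3-methyl-2-oxobut-3-enoic acid
Product: 4 (2S,3E)-4-(3,4-dimethoxyphenyl)-2-hydroxy-3-methylbut-3-enoic acid
Conditions: [RuCl(C6H6)((S)-SunPhos)]Cl (1 mol %), H2 (20 bar), MeOH, 50 °C
Reagents that add atoms: none
Why: Noyori-type asymmetric hydrogenation of the α-keto acid on a divalent ruthenium diphosphine catalyst, in which carboxylate chelation directs hydride delivery and the ligand sets the (S)-carbinol, while the trisubstituted styrenyl alkene should survive at this temperature.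

Step 3
Reactants: 4 (2S,3E)-4-(3,4-dimethoxyphenyl)-2-hydroxy-3-methylbut-3-enoic acid; 5 2,2-dimethylpropanal (pivaldehyde)
Product: 6 (2S,5S)-2-tert-butyl-5-[(E)-1-(3,4-dimethoxyphenyl)prop-1-en-2-yl]-1,3-dioxolan-4-one
Conditions: TsOH·H2O (cat.), pentane, reflux with water separator; recrystallisation
Reagents that add atoms: none
Why: Acid-catalysed, reversible acetalisation should favour the cis-2,5-disubstituted dioxolanone, so the (S)-carbinol centre fixes the new acetal centre as (2S) (self-regeneration of stereocentres), and crystallisation should remove the trans isomer.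

Step 4
Reactants: 7 but-3-yn-2-one; 8 3-chloroprop-1-ene (allyl chloride)
Product: 9 (3Z)-3-(chloromethylidene)hex-5-en-2-one
Conditions: PdCl2(PhCN)2 (5 mol %), LiCl (2 equiv), 8 in excess, THF, 0 °C to rt
Reagents that add atoms: none
Why: Palladium-catalysed chloroallylation (halopalladation–allylation) of the ynone: with excess chloride, chloride adds anti to divalent palladium at the β-carbon, the α-vinylpalladium species inserts allyl chloride and β-chloride elimination returns PdCl2, so chlorine should end cis to the acetyl group (Z).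

Step 5
Reactants: 6 (2S,5S)-2-tert-butyl-5-[(E)-1-(3,4-dimethoxyphenyl)prop-1-en-2-yl]-1,3-dioxolan-4-one; 9 (3Z)-3-(chloromethylidene)hex-5-en-2-one
Product: 12 (4S)-4,5-dihydroxy-4-[(E)-1-(3,4-dimethoxyphenyl)prop-1-en-2-yl]-2-(prop-2-en-1-yl)cyclohexa-2,5-dien-1-one, via lithium dienolate 10 (not isolated), via vinylation adduct 11 (not isolated)
Conditions: LiN(SiMe3)2 (1.05 equiv), THF, −78 °C; 9, −78 to −30 °C; then LiN(SiMe3)2 (1.2 equiv), −78 °C to rt; aq. NH4Cl
Reagents that add atoms: none
Why: LiN(SiMe3)2 converts 6 into the planar lithium dienolate 10, whose α-carbon adds to the chlorine-bearing β-carbon of 9 on the face anti to the tert-butyl group, and chloride then leaves with retention of alkene geometry (addition–elimination, nucleophilic vinylic substitution), which forms the C3–C4 bond and the quaternary centre in 11 with the acetyl group cis to the new bond. The second equivalent of base forms the cross-conjugated methyl ketone enolate, which attacks the lactone carbonyl (intramolecular Claisen/Dieckmann acylation, 6-exo-trig) to form the C5–C6 bond; the acylal then collapses, pivaldehyde is released and the sequence is driven by the stabilised diketonate. The closest known reaction types are the Michael–Claisen [4+2] annulation that gives cyclohexane-1,3-diones and the alkylation of 2-tert-butyl-1,3-dioxolan-4-one enolates (self-regeneration of stereocentres). The configuration at C4 is controlled only by the acetal tert-butyl group, because the original carbinol centre is trigonal in 10. The step needs α- rather than γ-attack of the dienolate (the α-carbon carries the highest charge and γ-attack would break the styrene conjugation), substitution rather than carbonyl addition (aldol addition to the acetyl group is reversible, chloride loss is not) and the Z-enone (secured by the Z-chloride and the stereoretentive substitution, since only this isomer can close).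

Step 6
Reactants: 12 (4S)-4,5-dihydroxy-4-[(E)-1-(3,4-dimethoxyphenyl)prop-1-en-2-yl]-2-(prop-2-en-1-yl)cyclohexa-2,5-dien-1-one
Product: 13 (7aS)-7a-[(E)-1-(3,4-dimethoxyphenyl)prop-1-en-2-yl]-2,2-dimethyl-6-(prop-2-en-1-yl)-1,3-benzodioxol-5(7aH)-one
Conditions: 2-methoxypropene (3 equiv), PPTS (cat.), 4 Å molecular sieves, CH2Cl2, 0 °C to rt
Reagents that add atoms: 2-methoxypropene, COC(C)=C
Why: Compound 12 is a vinylogous α-hydroxy acid and acetonide formation is the vinylogue of dioxolanone formation; only the enol oxygen on C5 can close a five-membered ring with the C4 hydroxyl, so the two oxygens of the 1,3-dione are told apart and O1 stays a carbonyl.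

Step 7
Reactants: 13 (7aS)-7a-[(E)-1-(3,4-dimethoxyphenyl)prop-1-en-2-yl]-2,2-dimethyl-6-(prop-2-en-1-yl)-1,3-benzodioxol-5(7aH)-one
Product: 14 (4S)-4-hydroxy-5-methoxy-4-[(E)-1-(3,4-dimethoxyphenyl)prop-1-en-2-yl]-2-(prop-2-en-1-yl)cyclohexa-2,5-dien-1-one
Conditions: NaOMe (0.3 equiv), MeOH, 0 °C to rt
Reagents that add atoms: methanol (as NaOMe/MeOH), CO
Why: Methoxide adds to C5, the β-carbon of the vinylogous ester, and expels the acetal oxygen (addition–elimination, the vinylogue of dioxolanone methanolysis); the hemiketal alkoxide then loses acetone, which should leave the C5 methyl enol ether and the free C4 carbinol without touching the stereocentre.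

Step 8
Reactants: 14 (4S)-4-hydroxy-5-methoxy-4-[(E)-1-(3,4-dimethoxyphenyl)prop-1-en-2-yl]-2-(prop-2-en-1-yl)cyclohexa-2,5-dien-1-one
Product: 15 (4S)-4,5-dimethoxy-4-[(E)-1-(3,4-dimethoxyphenyl)prop-1-en-2-yl]-2-(prop-2-en-1-yl)cyclohexa-2,5-dien-1-one (CNP0127782.2)
Conditions: NaH, MeI, THF–DMF, 0 °C
Reagents that add atoms: iodomethane, CI
Why: Williamson methylation of the tertiary alkoxide; the dienone has no enolisable α-position, so only O-methylation should occur and the C4 configuration is untouched.

Compound list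
1 | 3,4-dimethoxybenzaldehyde | COc1ccc(C=O)cc1OC | starting material
2 | 2-oxobutanoic acid | CCC(=O)C(=O)O | starting material
3 | (E)-4-(3,4-dimethoxyphenyl)-3-methyl-2-oxobut-3-enoic acid | COc1ccc(/C=C(\C)C(=O)C(=O)O)cc1OC | intermediate
4 | (2S,3E)-4-(3,4-dimethoxyphenyl)-2-hydroxy-3-methylbut-3-enoic acid | COc1ccc(/C=C(\C)[C@H](O)C(=O)O)cc1OC | intermediate
5 | 2,2-dimethylpropanal (pivaldehyde) | CC(C)(C)C=O | starting material
6 | (2S,5S)-2-tert-butyl-5-[(E)-1-(3,4-dimethoxyphenyl)prop-1-en-2-yl]-1,3-dioxolan-4-one | COc1ccc(/C=C(\C)[C@@H]2O[C@H](C(C)(C)C)OC2=O)cc1OC | intermediate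
7 | but-3-yn-2-one | CC(=O)C#C | starting material
8 | 3-chloroprop-1-ene (allyl chloride) | C=CCCl | starting material
9 | (3Z)-3-(chloromethylidene)hex-5-en-2-one | CC(=O)/C(CC=C)=C\Cl | intermediate
10 | lithium (2S)-2-tert-butyl-5-[(E)-1-(3,4-dimethoxyphenyl)prop-1-en-2-yl]-1,3-dioxol-4-olate (lithium dienolate of 6) | COc1ccc(/C=C(\C)C2=C([O-])O[C@@H](C(C)(C)C)O2)cc1OC.[Li+] | intermediate
11 | (2S,5S)-5-[(1Z)-2-acetylpenta-1,4-dien-1-yl]-2-tert-butyl-5-[(E)-1-(3,4-dimethoxyphenyl)prop-1-en-2-yl]-1,3-dioxolan-4-one (vinylation adduct) | COc1ccc(/C=C(\C)[C@]2(/C=C(/CC=C)C(C)=O)O[C@H](C(C)(C)C)OC2=O)cc1OC | intermediate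
12 | (4S)-4,5-dihydroxy-4-[(E)-1-(3,4-dimethoxyphenyl)prop-1-en-2-yl]-2-(prop-2-en-1-yl)cyclohexa-2,5-dien-1-one (enol form of the ring 1,3-dione) | C=CCC1=C[C@](O)(/C(C)=C/c2ccc(OC)c(OC)c2)C(O)=CC1=O | intermediate
13 | (7aS)-7a-[(E)-1-(3,4-dimethoxyphenyl)prop-1-en-2-yl]-2,2-dimethyl-6-(prop-2-en-1-yl)-1,3-benzodioxol-5(7aH)-one (acetonide across O4 and O5) | C=CCC1=C[C@@]2(/C(C)=C/c3ccc(OC)c(OC)c3)OC(C)(C)OC2=CC1=O | intermediate
14 | (4S)-4-hydroxy-5-methoxy-4-[(E)-1-(3,4-dimethoxyphenyl)prop-1-en-2-yl]-2-(prop-2-en-1-yl)cyclohexa-2,5-dien-1-one | C=CCC1=C[C@](O)(/C(C)=C/c2ccc(OC)c(OC)c2)C(OC)=CC1=O | intermediate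
15 | (4S)-4,5-dimethoxy-4-[(E)-1-(3,4-dimethoxyphenyl)prop-1-en-2-yl]-2-(prop-2-en-1-yl)cyclohexa-2,5-dien-1-one (CNP0127782.2) | C=CCC1=C[C@](OC)(/C(C)=C/c2ccc(OC)c(OC)c2)C(OC)=CC1=O | target

Total step count: 8. Longest linear sequence: 7 steps (steps 1, 2, 3, 5, 6, 7, 8).

Steps most likely to fail

Step 5. The Z geometry may be lost during the vinylic substitution: a long-lived carbanion can rotate before chloride leaves, and the resulting E-enone cannot cyclise. Carbonyl addition or proton transfer between the dienolate and the methyl ketone may also compete. The fallback sets out from 6 and comes back at 14. The dienolate of 6 is added instead to 3-methylidenehex-5-en-2-one F1 (from hex-5-en-2-one, aqueous formaldehyde and diisopropylammonium trifluoroacetate). This is an ordinary Michael addition to an unsubstituted methylene terminus, so no alkene geometry is involved. After warming, enolate equilibration and a second portion of LiN(SiMe3)2 close the ring in the same flask by the same Claisen acylation, giving (4S)-3,4-dihydroxy-4-[(E)-1-(3,4-dimethoxyphenyl)prop-1-en-2-yl]-6-(prop-2-en-1-yl)cyclohex-2-en-1-one F2 as a mixture of C6 epimers. 2-Methoxypropene and PPTS convert it into (7aS)-7a-[(E)-1-(3,4-dimethoxyphenyl)prop-1-en-2-yl]-2,2-dimethyl-6-(prop-2-en-1-yl)-7,7a-dihydro-1,3-benzodioxol-5(6H)-one F3. NaOMe in MeOH then gives (4S)-4-hydroxy-3-methoxy-4-[(E)-1-(3,4-dimethoxyphenyl)prop-1-en-2-yl]-6-(prop-2-en-1-yl)cyclohex-2-en-1-one F4. Dehydrogenation of the ketone with IBX in DMSO at 70 °C introduces the missing ring double bond and returns 14.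

Step 4. Chloropalladation may occur syn instead of anti, which would place chlorine trans to the acetyl group, and the ynone may oligomerise.

Step 6. Closure of the five-membered acetal may be incomplete, or acid may induce a ketol-type rearrangement of the tertiary carbinol next to the dione. The fallback sets out from 12 and comes back at 14. Compound 12 is methylated without a directing ring, using Me3SiCHN2 in MeOH–toluene. Compound 14 is separated by chromatography from its regioisomeric enol ether (6S)-6-hydroxy-3-methoxy-6-[(E)-1-(3,4-dimethoxyphenyl)prop-1-en-2-yl]-4-(prop-2-en-1-yl)cyclohexa-2,4-dien-1-one F5. F5 is hydrolysed back to 12 with aqueous LiOH and recycled.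

Further compounds
F1 | step 5 | 3-methylidenehex-5-en-2-one | CC(=O)C(=C)CC=C
F2 | step 5 | (4S)-3,4-dihydroxy-4-[(E)-1-(3,4-dimethoxyphenyl)prop-1-en-2-yl]-6-(prop-2-en-1-yl)cyclohex-2-en-1-one (C6 epimers) | C=CCC1C[C@](O)(/C(C)=C/c2ccc(OC)c(OC)c2)C(O)=CC1=O
F3 | step 5 | (7aS)-7a-[(E)-1-(3,4-dimethoxyphenyl)prop-1-en-2-yl]-2,2-dimethyl-6-(prop-2-en-1-yl)-7,7a-dihydro-1,3-benzodioxol-5(6H)-one (C6 epimers) | C=CCC1C[C@@]2(/C(C)=C/c3ccc(OC)c(OC)c3)OC(C)(C)OC2=CC1=O
F4 | step 5 | (4S)-4-hydroxy-3-methoxy-4-[(E)-1-(3,4-dimethoxyphenyl)prop-1-en-2-yl]-6-(prop-2-en-1-yl)cyclohex-2-en-1-one (C6 epimers) | C=CCC1C[C@](O)(/C(C)=C/c2ccc(OC)c(OC)c2)C(OC)=CC1=O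
F5 | step 6 | (6S)-6-hydroxy-3-methoxy-6-[(E)-1-(3,4-dimethoxyphenyl)prop-1-en-2-yl]-4-(prop-2-en-1-yl)cyclohexa-2,4-dien-1-one | C=CCC1=C[C@](O)(/C(C)=C/c2ccc(OC)c(OC)c2)C(=O)C=C1OC
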